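The earlier runs and the new flask come from a simulation from invented constants; scatter was added.

**Amounts charged.** Wednesday's, Thursday's, Saturday's and Tuesday's were charged with the same amounts, 3.00 equiv of reagent among them, and parted by temperature.

| flask | left-handed substrate | right-handed substrate | reagent | temperature | remark | time |
|---|---|---|---|---|---|---|
| birch | 0.010 M | 0.010 M | 1.5 equiv | 20 °C | run made earlier |  |
| ash | 0.010 M | 0.010 M | 6 equiv | 55 °C | run made earlier |  |
| Wednesday's | 0.010 M | 0.010 M | 3.00 equiv | 55 °C |  | 1.5 h |
| Thursday's | 0.010 M | 0.010 M | 3.00 equiv |  | at 85 °C until 25 min, from then on at 25 °C | 1.5 h |
| Saturday's | 0.010 M | 0.010 M | 3.00 equiv | 85 °C |  | 1.5 h |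
| Tuesday's | 0.010 M | 0.010 M | 3.00 equiv | 25 °C |  | 1.5 h |

- birch (time / h: left-handed product / %, right-handed product / %): 0.500: 7.6, 3.2; 1.33: 12.9, 6.4; 2.50: 21.6, 11.4; 4.00: 23.1, 12.3; 5.00: 28.3, 14.6
- ash (time / min: left-handed product / %, right-handed product / %): 5.00: 21.3, 30.6; 15.0: 33.7, 45.5; 25.0: 35.6, 52.7; 40.0: 38.2, 56.7; 50.0: 39.3, 56.0

(scatter of a reading: 1 percentage point)

- reagent is single-handed; left-handed substrate and right-handed substrate are mirror images of each other, charged as a racemate, each of them at the stated concentration
- the earlier runs were read with a standard deviation of 1 percentage point
- an excess is the difference of the two amounts in percent of their sum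
- an excess is below zero if the other one leads
- the handed part of reagent does not stay in what it makes, so the products of the two hands are mirror images too

- the flask that comes out highest in excess of left-handed product over right-handed product, or "all alike" when all lie within 1.5 percentage points (Wednesday's / Thursday's / Saturday's / Tuesday's / all alike)
- excess of left-handed product over right-handed product at the end, Wednesday's
- excess of left-handed product over right-handed product at the end, Thursday's
- excess of left-handed product over right-handed product at the end, Saturday's
- excess of left-handed product over right-handed product at the end, Tuesday's

**Warm end.** I reckoned through the selectivity factor s, the rate constant of making left-handed product over that of making right-handed product. In the ash run right-handed product was read at 56.7%, more than the half of the total charged that was right-handed substrate. I therefore took the two hands of substrate to interconvert and stand level. Then s is the product ratio, which over the last 3 readings was 0.684.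

**Cold end.** The birch run required no interconversion, so I assumed that each hand drew on its own stock. Averaged over its last 3 readings, 48.7% of the left-handed charge and 25.5% of the right-handed charge had gone. The ratio of the logarithms of what remained gave s = 2.26, above the plain ratio of 1.91.

**The join.** A straight line of ln s against reciprocal temperature gave 27.3 kJ/mol, the selectivity gap: the activation energy of making right-handed product minus that of making left-handed product. With level substrates the excess is s minus one, divided by s plus one. That gave me −18.8% for Wednesday's and, with 0.295 as s, −54.4% for Saturday's.

**Speed.** Taking the rate as proportional to reagent, I reckoned from the ash run's first reading a half-life of substrate of 9.47 min at 3.00 equiv and 55 °C. Thursday's change at 25 min comes later than that half-life, which I had reckoned for a cooler flask than Thursday's first stage, so I put Thursday's with Saturday's. For the start of Tuesday's I reckoned 1.87 as s, an excess of 30.3%, and I expected that excess to sink as left-handed substrate thinned.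

**The forecast.** It named Tuesday's, with −16%, −47%, −48% and 26% in the order asked, and held that “the cooling comes too late to matter”. On Saturday's it stood above my figure.

**The flasks.** Tuesday's came out highest, and the four excesses were −18.8%, −53.6%, −53.8% and 23.0%.

    reagent + right-handed substrate → right-handed product (k = 0.00483 /M/s, Ea = 74.0 kJ/mol)
    left-handed substrate ⇌ right-handed substrate (k = 1.35 × 10⁻⁴ /s, Ea = 95.0 kJ/mol)
    2 reagent → self-condensation product (k = 0.00231 /M/s, Ea = 51.0 kJ/mol)
    reagent + left-handed substrate → left-handed product (k = 0.00863 /M/s, Ea = 47.0 kJ/mol)
    (constants at 25 °C)

**Level hands.** In Saturday's at 0.0200 h, the forward step took left-handed substrate to right-handed substrate at 26 times the rate at which left-handed substrate went to left-handed product, and at 1.50 h at 850 times. Saturday's ended with 0.516% of left-handed substrate and 0.515% of right-handed substrate. For a flask like Saturday's kept at 70 °C, the gap of 27.3 kJ/mol gives s = 0.441 and an excess of −38.8%; that flask gave −38.2%.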